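The teal run ends with far less target than side product A, 9.5 % against 81.0 % at 20.0 d, and the books of the new flask open from that comparison.

| flask | starting material | partner | remark | time |
|---|---|---|---|---|
| green | 0.25 M | 1.2 equiv | run made earlier |  |
| teal | 0.38 M | 1.2 equiv | run made earlier |  |
| flask | 0.50 M | 1.20 equiv |  | 15 d |

| run | time / d | target / % | side product A / % | starting material / % |
|---|---|---|---|---|
| green | 1.67 | 6.0 | 39.2 | 9.1 |
| green | 5.00 | 8.8 | 64.3 | 2.5 |
| green | 8.00 | 9.4 | 72.5 | 0.3 |
| green | 12.0 | 12.0 | 75.3 | 1.5 |
| green | 20.0 | 12.7 | 75.4 | 0 |
| teal | 4.00 | 7.9 | 69.9 | 3.4 |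
| teal | 8.00 | 8.2 | 76.0 | 0.2 |
| teal | 10.0 | 9.1 | 75.5 | 0 |
| teal | 15.0 | 12.7 | 79.2 | 0.6 |
| teal | 20.0 | 9.5 | 81.0 | 0 |

(each reading ± 1 percentage point)

1. ratio of target to side product A at 3.0 h
2. ratio of target to side product A at 15 d
3. which of target and side product A there is more of at 15 d



Partner is charged at 1.20 equiv, so I keep the ledger in starting material, the limiting reagent. Its own entry closes early: the teal run reads 0 % of it at 10.0 d. Single teal ratios jump, 0.160 at 15.0 d and 0.117 at 20.0 d, so I replace the curves by their means over the last 3 teal readings, which bracket the asked time. That gives 0.133 for the split, mean target over mean side product A. The same mean in the more dilute green run is 0.153, larger, and I take that gap of 0.0200 as the error of the reckoning.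

The 2 product columns together average 89.0 % of the charge in the teal run, and 11.0 % stays an open entry. Shared out by the split and carried over from the teal run, my estimate for the flask at 15 d enters 78.6 % side product A and 10.4 % target. For 3.0 h no reading stands near, so I apply the split loosely there too.

The forecast gives 0.13 at 3.0 h and 0.12 at 15 d, below my split, with side product A ahead, expecting “a roughly constant ratio”.

The flask gives 0.101 at 3.0 h and 0.115 at 15 d, with side product A ahead, 81.1 % against 9.30 % of target. My split of 0.133 stands 0.0180 above the flask's ratio at 15 d, less than the gap I allowed.

    starting material ⇌ intermediate A (K = 6.80, k = 0.0850 h⁻¹)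
    starting material → intermediate B (k = 0.0130 h⁻¹)
    partner + intermediate A → side product A (k = 0.100 M⁻¹ h⁻¹)
    partner + intermediate B → target (k = 0.0660 M⁻¹ h⁻¹)
    partner + intermediate B ⇌ intermediate C (K = 12.0 M⁻¹, k = 0.0400 M⁻¹ h⁻¹)
    partner + intermediate C → side product B (k = 0.0460 M⁻¹ h⁻¹)
    partner + target → over-reaction product (k = 0.00750 M⁻¹ h⁻¹)

In this flask, the forward constant from starting material to intermediate A is 6.54 times that to intermediate B. With 31 % of that forward turnover going back, the net branch through intermediate A is still 4.51 times the other.

In the neighbour flask with 0.720 equiv of partner, I close the ledger on partner, one partner per product: the split enters 63.6 % of the starting material charged as side product A and 8.46 % as target. The computed neighbour flask holds 58.3 % side product A and 8.21 % target at 15 d, a ratio of 0.141, with 0.72 % of the partner's own charge left.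

The earlier runs and the new flask were generated by integration on assumed constants; noise was put on by code.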